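The constants were chosen freely, and the outcome is calculated.

Substrate is the slow member of this flask: it turns into intermediate with a half-life of 7.26 s, and the two nucleophiles then compete for each intermediate.

    substrate → intermediate (k1 = 0.0955 s⁻¹)
    first nucleophile + intermediate → target (k2 = 17.7 M⁻¹ s⁻¹)
    second nucleophile + intermediate → other capture product (k3 = 121 M⁻¹ s⁻¹)
    target ⇌ isomer of the product (K4 = 0.83, k4 = 0.255 s⁻¹)
    second nucleophile ⇌ dormant form (K5 = 0.210, k5 = 0.177 s⁻¹)

| setting | epsilon | alpha | zeta | eta | delta |
|---|---|---|---|---|---|
| substrate | 0.40 M (fed, over 15 s) | 0.40 M (in portions, 4, over 15 s) | 0.40 M | 0.40 M | 0.40 M |
| first nucleophile | 3.00 equiv | 3.00 equiv | 3.00 equiv | 3.00 equiv | 3.00 equiv |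
| second nucleophile | 1.05 equiv | 1.05 equiv | 1.05 equiv (fed, over 1.5 s) | 1.05 equiv (fed, over 15 s) | 1.05 equiv |
| time | 40 s | 40 s | 40 s | 40 s | 40 s |
| remark | all else is in the flask from the start; the feed brings no volume worth counting | first portion at the start, last at 15 s | all else is in the flask from the start; the feed brings no volume worth counting | all else is in the flask from the start; the feed brings no volume worth counting | everything together at the start |

1. the flask that comes out highest in share of target in target plus other capture product, or "all alike" when all lie within 1.5 percentage points (epsilon / alpha / zeta / eta / delta / all alike)
2. share of target in target plus other capture product at the end, epsilon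
3. share of target in target plus other capture product at the end, alpha
4. share of target in target plus other capture product at the end, zeta
5. share of target in target plus other capture product at the end, eta
6. share of target in target plus other capture product at the end, delta

At the charged amounts, the constants become these times:

- intermediate, life under both captures: 0.0139 s
- second nucleophile and dormant form, relaxation: 0.981 s
- target and isomer of the product, relaxation: 1.78 s
- substrate, half-life: 7.26 s
- feeds of second nucleophile: 1.5 s and 15 s

The first row lies far below the fourth, so substrate decay is the rate-limiting step and the intermediate sits at steady state. What matters is then the ratio of its two captures.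

The second row is also shorter than the fourth, so the pool of second nucleophile plus dormant form stays about 82.6% free. The third row is shorter too, so about 54.6% of the first nucleophile's product stands as target at the end.

From this comes the break-even pool, the pool at which both captures run equally fast, with first nucleophile at its charge: 0.212 M. A pool P gives the second nucleophile the capture share P/(P+break-even pool).

The last row now reads against the fourth. The quick feed of zeta ends before the half-life, but the slow feed of eta outlasts it. At the half-life eta has received 0.203 M, while delta was charged 0.420 M at the start. Epsilon and alpha, fed with substrate, have that same charge of second nucleophile from the start.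

The pool at the half-life is taken as the amount delivered less half of what second nucleophile captures from the substrate charged, at the share that pool gives, with nearly all of the substrate reckoned as captured by 40 s. Solving gives 0.303 M for delta and 0.128 M for eta.

The target share is then 27.7% for delta, and the same reckoning serves zeta, epsilon and alpha. For eta it is 47.6%, so the pick is eta.

The forecast also picks eta, at 43.6%, with 27.4%, 27.3%, 28.8% and 27.2% for epsilon, alpha, zeta and delta. It counts “only about 54.6% of the first-nucleophile product remains as target”. Its eta lies 4 percentage points below this reckoning.

The flask gives eta: 43.4% for eta, against 27.3%, 27.3%, 28.7% and 27.2% for epsilon, alpha, zeta and delta. In eta the mean [second nucleophile] over the first 15 s was 0.133 M, below the free level at break-even, 0.175 M.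

The neighbour flask is eta with 5.10 equiv of first nucleophile. Its break-even pool is 0.361 M, its pool at the half-life 0.146 M, and its reckoned share 57.4%. The computed flask gives 54.1%.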